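Ring A is built last, on a side chain already esterified to O4' of ring B. The feature exploited is the meta relationship of C2–OH and C4–OMe on ring A with the CH2O-bearing C3 between them, next to the C1 ester carbon and C6–CH3: the pattern a vinylketene and a 1-methoxyalkyne deliver. One operation (photochemical Wolff shift, ketene–alkyne cycloaddition, 4π opening, 6π closure) forms C5–C6, C2–C3, C4–C5 and C1–C2 and the whole ring, with no stereocentre. The precursor is the ring B aryl ester of (E)-5-diazo-3-methyl-4-oxopent-2-enoic acid, made by diazo transfer to a methyl ketone instead of diazomethane acylation; its partner is TBS-protected 3-methoxyprop-2-yn-1-ol.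

Key step: step 8

Remark: precursor 9 and product 18 map atom by atom onto the target, so their constitution is kept; the hydrogen-bonded 2-hydroxyl of ring B stays unprotected and is assumed inert to carbodiimide acylation and, under dilution and alkyne excess, to the ketene; it takes up one extra equivalent of base in step 5.

Step 1
Reactants: 1 2,5-dimethylresorcinol
Product: 2 2,4-dihydroxy-3,6-dimethylbenzoic acid
Conditions: KHCO3, CO2 (1 atm), glycerol, 130 °C; then cold aq. HCl
Reagents that add atoms: carbon dioxide, O=C=O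
Why: Kolbe–Schmitt carboxylation of the electron-rich potassium phenoxide, in which the two open ring positions are equivalent (each ortho to one OH and para to the other), so only one acid can form.

Step 2
Reactants: 2 2,4-dihydroxy-3,6-dimethylbenzoic acid
Product: 3 benzyl 2,4-dihydroxy-3,6-dimethylbenzoate
Conditions: BnBr, KHCO3, DMF, 20 °C
Reagents that add atoms: benzyl bromide, BrCc1ccccc1
Why: SN2 O-alkylation of the carboxylate, the only group ionized by hydrogencarbonate, should leave both phenols free and give the benzyl ester customary for depside B rings.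

Step 3
Reactants: 4 glyoxylic acid monohydrate, 5 3-(triphenylphosphoranylidene)butan-2-one
Product: 6 (2E)-3-methyl-4-oxopent-2-enoic acid
Conditions: THF, 20→50 °C; aq. NaHCO3 extraction, then HCl
Reagents that add atoms: none
Why: Wittig olefination of the highly electrophilic aldehyde by the acyl-stabilized ylide should give, under thermodynamic control, the E alkene with CO2H trans to the acetyl group, and the acid is separated from Ph3PO by base extraction.

Step 4
Reactants: 3 benzyl 2,4-dihydroxy-3,6-dimethylbenzoate, 6 (2E)-3-methyl-4-oxopent-2-enoic acid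
Product: 7 benzyl 2-hydroxy-3,6-dimethyl-4-{[(2E)-3-methyl-4-oxopent-2-enoyl]oxy}benzoate
Conditions: DCC, DMAP (0.1 equiv), CH2Cl2, 0→20 °C
Reagents that add atoms: none
Why: Steglich esterification should acylate only the 4-hydroxyl, because the 2-hydroxyl is locked in a hydrogen bond to the benzyl ester and flanked by a methyl group.

Step 5
Reactants: 7 benzyl 2-hydroxy-3,6-dimethyl-4-{[(2E)-3-methyl-4-oxopent-2-enoyl]oxy}benzoate
Product: 9 benzyl 4-{[(2E)-5-diazo-3-methyl-4-oxopent-2-enoyl]oxy}-2-hydroxy-3,6-dimethylbenzoate, via trifluoroacetyl diketone 8 (not isolated)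
Conditions: LiN(SiMe3)2 (2.2 equiv), THF, −78 °C; CF3CO2CH2CF3, −78 °C; dilute aq. HCl work-up; then 4-AcNHC6H4SO2N3, Et3N, H2O (1 equiv), MeCN, 20 °C
Reagents that add atoms: 4-acetamidobenzenesulfonyl azide, CC(=O)Nc1ccc(S(=O)(=O)N=[N+]=[N-])cc1 (supplies the two diazo nitrogens of 9); 2,2,2-trifluoroethyl trifluoroacetate, O=C(OCC(F)(F)F)C(F)(F)F (supplies the trifluoroacetyl group of 8 only, which is lost again)
Why: Detrifluoroacetylative diazo transfer (kinetic enolization of the acetyl methyl, the only enolizable site of the ketone, Claisen C-trifluoroacetylation to 8, then Regitz-type diazo transfer with loss of the trifluoroacetyl group) should install the diazo group without diazomethane, which would add as a 1,3-dipole to the fumarate-like double bond.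

Step 6
Reactants: 10 chloroacetaldehyde dimethyl acetal
Product: 12 3-methoxyprop-2-yn-1-ol, via lithium methoxyacetylide 11 (not isolated)
Conditions: LiNEt2 (3.1 equiv, from n-BuLi and Et2NH), THF, 0 °C; (CH2O)n, 0→20 °C; aq. NH4Cl
Reagents that add atoms: formaldehyde (as paraformaldehyde), C=O
Why: Successive amide-induced loss of methanol and of HCl followed by metalation should give acetylide 11, which adds to formaldehyde (acetylide 1,2-addition), and the work-up is kept non-acidic because ynol ethers hydrate readily.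

Step 7
Reactants: 12 3-methoxyprop-2-yn-1-ol
Product: 13 tert-butyl[(3-methoxyprop-2-yn-1-yl)oxy]dimethylsilane
Conditions: TBSCl, imidazole, CH2Cl2, 0→20 °C
Reagents that add atoms: tert-butyldimethylsilyl chloride, CC(C)(C)[Si](C)(C)Cl
Why: Silylation of a primary alcohol with imidazole-activated silyl chloride proceeds under basic conditions that the acid-labile ynol ether tolerates.

Step 8
Reactants: 9 benzyl 4-{[(2E)-5-diazo-3-methyl-4-oxopent-2-enoyl]oxy}-2-hydroxy-3,6-dimethylbenzoate, 13 tert-butyl[(3-methoxyprop-2-yn-1-yl)oxy]dimethylsilane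
Product: 18 benzyl 4-{[3-({[tert-butyl(dimethyl)silyl]oxy}methyl)-2-hydroxy-4-methoxy-6-methylbenzoyl]oxy}-2-hydroxy-3,6-dimethylbenzoate, via vinylketene 14 (not isolated), via vinylcyclobutenone 15 (not isolated), via dienylketene 16 (not isolated), via cyclohexadienone 17 (not isolated)
Conditions: 13 (3 equiv), hν (365 nm LEDs, Pyrex), degassed ClCH2CH2Cl (0.05 M), 20 °C; then 80 °C in the dark
Reagents that add atoms: none
Why: Excitation of the diazoketone expels N2 and the alkenyl group migrates to the former diazo carbon (Wolff rearrangement, C5–C6) to give vinylketene 14, whose carbonyl carbon is attacked by the alkyne carbon remote from OMe, so that a (2+2) cycloaddition gives cyclobutenone 15 (C2–C3 and C4–C5). On warming, 15 opens by 4π electrocyclic cleavage to dienylketene 16, and ring A closes by thermal disrotatory 6π electrocyclization (C1–C2, six-membered carbocycle) to dienone 17, which enolizes to the phenol. The closest known reaction is the Danheiser benzannulation in its photochemical diazoketone form, for which 1-alkoxyalkynes are established partners; only the ester at the cyclizing terminus is new. No stereocentre is created in the product, and the sp3 carbons of 15 and 17 are transient and racemic. The selectivity needed is regiochemical (CH2OTBS at C3, between C2–OH and C4–OMe) and is secured by the polarization of the ynol ether, while the E enoate holds the aryl ester trans to the ketene, so that its carbonyl oxygen cannot close onto the ketene and only hydrogen points inward at C1 in the 6π step. Light of 365 nm should be absorbed by the diazo chromophore but not by the aryl esters (no photo-Fries pathway), and dilution plus excess 13 favour cycloaddition over acylation of the hydrogen-bonded phenols by 14.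

Step 9
Reactants: 18 benzyl 4-{[3-({[tert-butyl(dimethyl)silyl]oxy}methyl)-2-hydroxy-4-methoxy-6-methylbenzoyl]oxy}-2-hydroxy-3,6-dimethylbenzoate
Product: 19 4-{[3-({[tert-butyl(dimethyl)silyl]oxy}methyl)-2-hydroxy-4-methoxy-6-methylbenzoyl]oxy}-2-hydroxy-3,6-dimethylbenzoic acid
Conditions: H2 (1 atm), Pd/C (10% Pd), EtOAc, 20 °C
Reagents that add atoms: none
Why: Catalytic hydrogenolysis of the benzyl ester in a neutral aprotic solvent should spare the depside ester and the benzylic silyl ether, which resists C–O hydrogenolysis far better than the free o-hydroxybenzylic alcohol would.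

Step 10
Reactants: 19 4-{[3-({[tert-butyl(dimethyl)silyl]oxy}methyl)-2-hydroxy-4-methoxy-6-methylbenzoyl]oxy}-2-hydroxy-3,6-dimethylbenzoic acid
Product: 20 3-alpha-hydroxybarbatic acid (2-hydroxy-4-{[2-hydroxy-3-(hydroxymethyl)-4-methoxy-6-methylbenzoyl]oxy}-3,6-dimethylbenzoic acid)
Conditions: HF·pyridine, pyridine, THF, 0→20 °C
Reagents that add atoms: none
Why: Fluoride-driven Si–O cleavage (desilylation) under buffered, weakly acidic conditions should leave the base-sensitive depside ester intact and not ionize the o-hydroxybenzylic alcohol.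

Compound list
1 | 2,5-dimethylresorcinol (2,5-dimethylbenzene-1,3-diol) | Cc1cc(O)c(C)c(O)c1 | starting material
2 | 2,4-dihydroxy-3,6-dimethylbenzoic acid | Cc1cc(O)c(C)c(O)c1C(=O)O | intermediate
3 | benzyl 2,4-dihydroxy-3,6-dimethylbenzoate | Cc1cc(O)c(C)c(O)c1C(=O)OCc1ccccc1 | intermediate
4 | glyoxylic acid monohydrate (2,2-dihydroxyacetic acid) | OC(O)C(=O)O | starting material
5 | 3-(triphenylphosphoranylidene)butan-2-one | CC(=O)C(C)=P(c1ccccc1)(c1ccccc1)c1ccccc1 | starting material
6 | (2E)-3-methyl-4-oxopent-2-enoic acid | CC(=O)/C(C)=C/C(=O)O | intermediate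
7 | benzyl 2-hydroxy-3,6-dimethyl-4-{[(2E)-3-methyl-4-oxopent-2-enoyl]oxy}benzoate | CC(=O)/C(C)=C/C(=O)Oc1cc(C)c(C(=O)OCc2ccccc2)c(O)c1C | intermediate
8 | benzyl 2-hydroxy-3,6-dimethyl-4-{[(2E)-7,7,7-trifluoro-3-methyl-4,6-dioxohept-2-enoyl]oxy}benzoate (trifluoroacetyl diketone) | O=C(CC(=O)C(F)(F)F)/C(C)=C/C(=O)Oc1cc(C)c(C(=O)OCc2ccccc2)c(O)c1C | intermediate
9 | benzyl 4-{[(2E)-5-diazo-3-methyl-4-oxopent-2-enoyl]oxy}-2-hydroxy-3,6-dimethylbenzoate | [N-]=[N+]=CC(=O)/C(C)=C/C(=O)Oc1cc(C)c(C(=O)OCc2ccccc2)c(O)c1C | intermediate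
10 | chloroacetaldehyde dimethyl acetal (2-chloro-1,1-dimethoxyethane) | COC(CCl)OC | starting material
11 | lithium methoxyacetylide | [Li]C#COC | intermediate
12 | 3-methoxyprop-2-yn-1-ol | COC#CCO | intermediate
13 | tert-butyl[(3-methoxyprop-2-yn-1-yl)oxy]dimethylsilane | COC#CCO[Si](C)(C)C(C)(C)C | intermediate
14 | benzyl 2-hydroxy-3,6-dimethyl-4-{[(2E)-3-methyl-5-oxopenta-2,4-dienoyl]oxy}benzoate (vinylketene) | O=C=C/C(C)=C/C(=O)Oc1cc(C)c(C(=O)OCc2ccccc2)c(O)c1C | intermediate
15 | benzyl 4-{[(2E)-3-[3-({[tert-butyl(dimethyl)silyl]oxy}methyl)-2-methoxy-4-oxocyclobut-2-en-1-yl]but-2-enoyl]oxy}-2-hydroxy-3,6-dimethylbenzoate (vinylcyclobutenone, racemic at the ring CH) | O=C1C(CO[Si](C)(C)C(C)(C)C)=C(OC)C1/C(C)=C/C(=O)Oc1cc(C)c(C(=O)OCc2ccccc2)c(O)c1C | intermediate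
16 | benzyl 4-{[(2E,4E)-6-({[tert-butyl(dimethyl)silyl]oxy}methyl)-5-methoxy-3-methyl-7-oxohepta-2,4,6-trienoyl]oxy}-2-hydroxy-3,6-dimethylbenzoate (dienylketene) | O=C=C(CO[Si](C)(C)C(C)(C)C)/C(OC)=C\C(C)=C\C(=O)Oc1cc(C)c(C(=O)OCc2ccccc2)c(O)c1C | intermediate
17 | benzyl 4-({[3-({[tert-butyl(dimethyl)silyl]oxy}methyl)-4-methoxy-6-methyl-2-oxocyclohexa-3,5-dien-1-yl]carbonyl}oxy)-2-hydroxy-3,6-dimethylbenzoate (cyclohexadienone, racemic at C1) | O=C1C(CO[Si](C)(C)C(C)(C)C)=C(OC)C=C(C)C1C(=O)Oc1cc(C)c(C(=O)OCc2ccccc2)c(O)c1C | intermediate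
18 | benzyl 4-{[3-({[tert-butyl(dimethyl)silyl]oxy}methyl)-2-hydroxy-4-methoxy-6-methylbenzoyl]oxy}-2-hydroxy-3,6-dimethylbenzoate | COc1cc(C)c(C(=O)Oc2cc(C)c(C(=O)OCc3ccccc3)c(O)c2C)c(O)c1CO[Si](C)(C)C(C)(C)C | intermediate
19 | 4-{[3-({[tert-butyl(dimethyl)silyl]oxy}methyl)-2-hydroxy-4-methoxy-6-methylbenzoyl]oxy}-2-hydroxy-3,6-dimethylbenzoic acid | COc1cc(C)c(C(=O)Oc2cc(C)c(C(=O)O)c(O)c2C)c(O)c1CO[Si](C)(C)C(C)(C)C | intermediate
20 | 3-alpha-hydroxybarbatic acid (2-hydroxy-4-{[2-hydroxy-3-(hydroxymethyl)-4-methoxy-6-methylbenzoyl]oxy}-3,6-dimethylbenzoic acid) | COc1cc(C)c(C(=O)Oc2cc(C)c(C(=O)O)c(O)c2C)c(O)c1CO | target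

Total step count: 10 steps.
Longest linear sequence: 7 steps (1, 2, 4, 5, 8, 9, 10).

Steps most likely to fail

Step 8. The vinylketene may be captured by a phenolic hydroxyl (of ring B or of product already formed) before it meets the alkyne. Light may isomerize the enoate from E to Z, after which the ester carbonyl can cyclize onto the ketene. The 6π closure may also be slow at a terminus that carries an acceptor, so that the dienylketene is diverted. The fallback makes ring A alone from an ester-free vinylketene and joins it to ring B by classical depside esterification. It sets out from alkyne 13 and phenol 3 and comes back at 18. Commercial 3-methylbut-3-en-2-one is taken through the sequence of step 5 to 1,1,1-trifluoro-5-methylhex-5-ene-2,4-dione F1 and then 1-diazo-3-methylbut-3-en-2-one F2. F2 and 13 under the conditions of step 8, an ordinary case of this benzannulation, should give 2-({[tert-butyl(dimethyl)silyl]oxy}methyl)-3-methoxy-5-methylphenol F3. Magnesium-mediated ortho-formylation (MgCl2, Et3N, (CH2O)n, MeCN, reflux) at the only free position ortho to OH should give 3-({[tert-butyl(dimethyl)silyl]oxy}methyl)-2-hydroxy-4-methoxy-6-methylbenzaldehyde F4. Pinnick oxidation (NaClO2, NaH2PO4, 2-methylbut-2-ene, t-BuOH/H2O) should give 3-({[tert-butyl(dimethyl)silyl]oxy}methyl)-2-hydroxy-4-methoxy-6-methylbenzoic acid F5. DCC esterification of F5 with the 4-hydroxyl of 3 in toluene gives 18.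

Step 5. The enolate may add to the electron-poor double bond of unreacted ketone, or take part in acyl transfer at the aryl ester, before it is trifluoroacetylated. The aryl ester may also be lost by hydrolysis during the amine/water stage. The fallback acylates diazomethane with a mesaconic half-ester chloride. It sets out from 3 and 4 and comes back at 9. Wittig reaction of 4 with commercial tert-butyl 2-(triphenylphosphoranylidene)propanoate should give (2E)-4-tert-butoxy-3-methyl-4-oxobut-2-enoic acid F6. DCC/DMAP esterification with 3 gives 4-{4-[(benzyloxy)carbonyl]-3-hydroxy-2,5-dimethylphenyl} 1-tert-butyl (2E)-2-methylbut-2-enedioate F7. CF3CO2H in CH2Cl2 removes the tert-butyl group to give (2E)-4-{4-[(benzyloxy)carbonyl]-3-hydroxy-2,5-dimethylphenoxy}-2-methyl-4-oxobut-2-enoic acid F8. (COCl)2 with catalytic DMF gives benzyl 4-{[(2E)-4-chloro-3-methyl-4-oxobut-2-enoyl]oxy}-2-hydroxy-3,6-dimethylbenzoate F9. Slow addition of F9 to excess ethereal CH2N2 at −20 °C with short contact time, so that acylation stays ahead of dipolar cycloaddition to the double bond, gives 9.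

Step 6. The threefold elimination may stop short, and the small ynol ether alcohol may be lost by hydration during work-up or by evaporation on concentration. The fallback reaches the acetylide from a dichlorovinyl ether. It sets out from commercial trichloroethylene and methanol in place of 10 and comes back at 11 or, with silylation in the same flask, at 13. Methoxide (KH, MeOH, THF) adds to trichloroethylene to give (E)-1,2-dichloro-1-methoxyethene F10. n-BuLi (2.2 equiv, THF, −78 °C) converts F10 into 11 by elimination and chlorine–lithium exchange. Paraformaldehyde and then TBSCl added to the lithium alkoxide give 13 without isolation of 12.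

Further compounds
F1 | step 8 | 1,1,1-trifluoro-5-methylhex-5-ene-2,4-dione | C=C(C)C(=O)CC(=O)C(F)(F)F
F2 | step 8 | 1-diazo-3-methylbut-3-en-2-one | C=C(C)C(=O)C=[N+]=[N-]
F3 | step 8 | 2-({[tert-butyl(dimethyl)silyl]oxy}methyl)-3-methoxy-5-methylphenol | COc1cc(C)cc(O)c1CO[Si](C)(C)C(C)(C)C
F4 | step 8 | 3-({[tert-butyl(dimethyl)silyl]oxy}methyl)-2-hydroxy-4-methoxy-6-methylbenzaldehyde | COc1cc(C)c(C=O)c(O)c1CO[Si](C)(C)C(C)(C)C
F5 | step 8 | 3-({[tert-butyl(dimethyl)silyl]oxy}methyl)-2-hydroxy-4-methoxy-6-methylbenzoic acid | COc1cc(C)c(C(=O)O)c(O)c1CO[Si](C)(C)C(C)(C)C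
F6 | step 5 | (2E)-4-tert-butoxy-3-methyl-4-oxobut-2-enoic acid | CC(C)(C)OC(=O)/C(C)=C/C(=O)O
F7 | step 5 | 4-{4-[(benzyloxy)carbonyl]-3-hydroxy-2,5-dimethylphenyl} 1-tert-butyl (2E)-2-methylbut-2-enedioate | CC(C)(C)OC(=O)/C(C)=C/C(=O)Oc1cc(C)c(C(=O)OCc2ccccc2)c(O)c1C
F8 | step 5 | (2E)-4-{4-[(benzyloxy)carbonyl]-3-hydroxy-2,5-dimethylphenoxy}-2-methyl-4-oxobut-2-enoic acid | OC(=O)/C(C)=C/C(=O)Oc1cc(C)c(C(=O)OCc2ccccc2)c(O)c1C
F9 | step 5 | benzyl 4-{[(2E)-4-chloro-3-methyl-4-oxobut-2-enoyl]oxy}-2-hydroxy-3,6-dimethylbenzoate | ClC(=O)/C(C)=C/C(=O)Oc1cc(C)c(C(=O)OCc2ccccc2)c(O)c1C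
F10 | step 6 | (E)-1,2-dichloro-1-methoxyethene | CO/C(Cl)=C\Cl
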